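**Plan**

- Retrosynthesis (quinone numbering C1=O, C2–OH, C3–Me, C4=O, C5–OH, C6–side chain): the ring is read as its cyclohexane-1,2,4,5-tetraone tautomer and cut at C1–C2 and C4–C5, the two bonds that each join two oxygen-bearing ring carbons. The side chain is then cut between its C13 and C14 (alkyne alkylation), and one ring carbonyl carbon is traced back to CO2.
- Enabling feature: C3 and C6 each sit between two oxygen-bearing carbons, so the ring is two malonyl-type C3 units (C2–C3–C4 and C5–C6–C1) joined head to head by two acyl–acyl bonds between carbons of like polarity.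
- Polarity reversal of one unit makes these bonds accessible: C2 and C4 as the carbanions of a bis(1,3-dithiane) (double acyl anion), and C5–C6–C1 as a (chlorocarbonyl)ketene (double acyl cation with no acidic C–H). Their [3+3] union closes the only ring at the final oxidation level.
- Forward: chain acid from 15-bromopentadecanoic acid and hex-1-yne, trans reduction, α-carboxylation with CO2, ketene formation; bis(dithiane) in one step; annulation; dithiane hydrolysis, after which tautomerisation gives the quinone.
- Stereochemistry: only the E alkene of the chain, set by dissolving-metal reduction of the alkyne in step 2 and not touched afterwards. The target has no stereocentre.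

Key step: step 6

Remark: the target is written as the 2,5-dihydroxy-1,4-benzoquinone tautomer of the given structure; the hydroxy-trione released in the last step is a tautomer of it at the same oxidation level.

**Step 1**
Reactants: 1 15-bromopentadecanoic acid; 2 hex-1-yne
Product: 4 henicos-16-ynoic acid, via hex-1-yn-1-yllithium 3 (not isolated)
Conditions: n-BuLi (3.1 equiv) on 2 (3.2 equiv), THF/DMPU, −78 to 0 °C; then 1, 0 °C to rt; 1 M HCl
Reagents that add atoms: none
Why: SN2 alkylation of a lithium acetylide by the primary bromide (acetylide alkylation); the first equivalent of 3 only converts the acid into its inert lithium carboxylate.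

**Step 2**
Reactants: 4 henicos-16-ynoic acid
Product: 5 (E)-henicos-16-enoic acid
Conditions: Na, NH3(l)/THF, −33 °C; NH4Cl; 1 M HCl
Reagents that add atoms: none
Why: Dissolving-metal reduction of the internal alkyne passes through the more stable trans-vinyl anion, which fixes the E geometry, while the carboxylate is not reduced.

**Step 3**
Reactants: 5 (E)-henicos-16-enoic acid
Product: 7 2-[(E)-nonadec-14-en-1-yl]propanedioic acid, via dilithium enediolate 6 (not isolated)
Conditions: LiN(i-Pr)2 (2.2 equiv), THF/DMPU, 0 to 45 °C; CO2 (g), −78 °C; cold 1 M HCl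
Reagents that add atoms: carbon dioxide O=C=O
Why: α-Carboxylation of a carboxylic acid dianion: enediolate 6 attacks CO2 at carbon to give the malonate, and cold acidification avoids decarboxylation.

**Step 4**
Reactants: 7 2-[(E)-nonadec-14-en-1-yl]propanedioic acid
Product: 9 (E)-2-(oxomethylidene)henicos-16-enoyl chloride, via malonyl dichloride 8 (not isolated)
Conditions: SOCl2 (neat), 45 °C; evaporate; toluene, 110 °C, N2 stream; evaporate, use crude
Reagents that add atoms: thionyl chloride O=S(Cl)Cl
Why: Acid chloride formation followed by thermal 1,2-elimination of HCl from the monosubstituted malonyl dichloride, the known route from malonic acids to (chlorocarbonyl)ketenes; this removes the only acidic C–H, and the isolated alkene is inert to SOCl2.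

**Step 5**
Reactants: 10 1,1,3,3-tetraethoxy-2-methylpropane
Product: 11 2,2'-(ethane-1,1-diyl)bis(1,3-dithiane)
Conditions: propane-1,3-dithiol (2.1 equiv), BF3·OEt2, CH2Cl2, 0 °C to rt
Reagents that add atoms: propane-1,3-dithiol SCCCS
Why: Lewis-acid transthioacetalisation of both acetal groups (dithioacetal formation), with the six-membered dithiane rings as the thermodynamic sink.

**Step 6**
Reactants: 11 2,2'-(ethane-1,1-diyl)bis(1,3-dithiane); 9 (E)-2-(oxomethylidene)henicos-16-enoyl chloride
Product: 13 6'-hydroxy-2'-methyl-5'-[(E)-nonadec-14-en-1-yl]dispiro[[1,3]dithiane-2,1'-cyclohexane-3',2''-[1,3]dithian]-5'-en-4'-one, via dilithio bis(dithiane) 12 (not isolated)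
Conditions: n-BuLi (2.2 equiv), THF, −30 to −10 °C; then this solution and 9 (THF) added together slowly into THF at −78 °C (about 0.01 M), to −20 °C; aq. NH4Cl
Reagents that add atoms: none
Why: Proposed new method: dianion 12 is a 1,3-bis(acyl anion) equivalent and ketene 9 a malonyl 1,3-bis(acyl cation) equivalent with no acidic C–H, so the first dithianyl carbanion should add to the ketene carbonyl carbon to give a lithium enolate, and the second should then attack the neighbouring acyl chloride (directly or after chloride loss to the acylketene) to give the lithium enolate of the cyclic 1,3-dione. The closest known reaction types are the Corey–Seebach C-acylation of 2-lithio-1,3-dithianes by acid chlorides and esters, the ring closure of dilithiated bis(dithianes) on 1,3-dielectrophiles, and the [3+3] cyclocondensation of (chlorocarbonyl)ketenes with 1,3-dinucleophiles; the combination with two carbon nucleophiles is new. The six-membered carbocycle is closed by an intermolecular addition followed by a 6-exo-trig addition–elimination. No lasting stereocentre arises: the C–Me methine is stereogenic only formally in the enol drawing, is not controlled, and becomes trigonal in the target. Cross- instead of homo-coupling is secured by the opposite polarity of the two C3 units, C–C bond formation instead of proton transfer by the ketene oxidation level of 9, ring closure instead of oligomerisation by the 1,3-spacing of the carbanions together with high dilution, and over-addition is blocked because the product forms as its enolate.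

**Step 7**
Reactants: 13 6'-hydroxy-2'-methyl-5'-[(E)-nonadec-14-en-1-yl]dispiro[[1,3]dithiane-2,1'-cyclohexane-3',2''-[1,3]dithian]-5'-en-4'-one
Product: 15 2,5-dihydroxy-3-methyl-6-[(E)-nonadec-14-en-1-yl]cyclohexa-2,5-diene-1,4-dione, via triketo-enol tautomer 14 (not isolated)
Conditions: HgCl2, CaCO3, MeCN/H2O 4:1, rt to 50 °C; then 1 M HCl
Reagents that add atoms: water O
Why: Corey–Seebach dithiane hydrolysis: thiophilic divalent mercury ionises the C–S bonds and water delivers the two carbonyl oxygens; the released hydroxy-trione 14 moves its C–Me hydrogen to oxygen to give the conjugated 2,5-dihydroxy-1,4-benzoquinone without a redox step, and HgCl2 should not add to the isolated alkene.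

**Compound list**

1 | 15-bromopentadecanoic acid | OC(=O)CCCCCCCCCCCCCCBr | starting material
2 | hex-1-yne | CCCCC#C | starting material
3 | hex-1-yn-1-yllithium | [Li]C#CCCCC | intermediate
4 | henicos-16-ynoic acid | CCCCC#CCCCCCCCCCCCCCCC(=O)O | intermediate
5 | (E)-henicos-16-enoic acid | CCCC/C=C/CCCCCCCCCCCCCCC(=O)O | intermediate
6 | dilithium (E)-henicosa-1,16-diene-1,1-diolate (enediolate of 5) | CCCC/C=C/CCCCCCCCCCCCCC=C(O[Li])O[Li] | intermediate
7 | 2-[(E)-nonadec-14-en-1-yl]propanedioic acid | CCCC/C=C/CCCCCCCCCCCCCC(C(=O)O)C(=O)O | intermediate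
8 | 2-[(E)-nonadec-14-en-1-yl]propanedioyl dichloride | CCCC/C=C/CCCCCCCCCCCCCC(C(=O)Cl)C(=O)Cl | intermediate
9 | (E)-2-(oxomethylidene)henicos-16-enoyl chloride, i.e. (chlorocarbonyl)[(E)-nonadec-14-en-1-yl]ketene | CCCC/C=C/CCCCCCCCCCCCCC(C(=O)Cl)=C=O | intermediate
10 | 1,1,3,3-tetraethoxy-2-methylpropane | CCOC(OCC)C(C)C(OCC)OCC | starting material
11 | 2,2'-(ethane-1,1-diyl)bis(1,3-dithiane) | CC(C1SCCCS1)C1SCCCS1 | intermediate
12 | 2,2'-(ethane-1,1-diyl)bis(2-lithio-1,3-dithiane) | CC(C1([Li])SCCCS1)C1([Li])SCCCS1 | intermediate
13 | 6'-hydroxy-2'-methyl-5'-[(E)-nonadec-14-en-1-yl]dispiro[[1,3]dithiane-2,1'-cyclohexane-3',2''-[1,3]dithian]-5'-en-4'-one (enol of the 2-alkylcyclohexane-1,3-dione with spiro 1,3-dithianes on both carbons flanking the C–Me carbon) | CCCC/C=C/CCCCCCCCCCCCCC1=C(O)C2(SCCCS2)C(C)C2(SCCCS2)C1=O | intermediate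
14 | 5-hydroxy-3-methyl-6-[(E)-nonadec-14-en-1-yl]cyclohex-5-ene-1,2,4-trione | CCCC/C=C/CCCCCCCCCCCCCC1=C(O)C(=O)C(C)C(=O)C1=O | intermediate
15 | 2,5-dihydroxy-3-methyl-6-[(E)-nonadec-14-en-1-yl]cyclohexa-2,5-diene-1,4-dione | CCCC/C=C/CCCCCCCCCCCCCC1=C(O)C(=O)C(C)=C(O)C1=O | target

**Step count**

Total steps: 7. Longest linear sequence: 6 (steps 1, 2, 3, 4, 6, 7).

**Steps most likely to fail**

1. Step 6. The second lithiation may be incomplete. The acid chloride or the acylketene may oligomerise faster than the ring closes. The carbanions may act as bases or electron donors instead of as carbon nucleophiles at the two hindered dithiane carbons.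
Fallback (known chemistry, sets out from 5 and 11, returns at 13): acid 5 is converted with 1,1'-carbonyldiimidazole and MeNHOMe·HCl into (E)-N-methoxy-N-methylhenicos-16-enamide F1. Dianion 12, made from 11 as before, is treated at −78 °C first with one equivalent of F1 and then with methyl chloroformate. After work-up this should give methyl 2-{1-[2-((E)-henicos-16-enoyl)-1,3-dithian-2-yl]ethyl}-1,3-dithiane-2-carboxylate F2 by two ordinary Corey–Seebach acylations. t-BuOK in THF then closes the ring by intramolecular Claisen (Dieckmann-type) condensation of the ketone α-methylene onto the ester, giving 13.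

2. Step 4. The malonic acid may decarboxylate before both acid chlorides have formed. Loss of HCl from 8 may be incomplete, and residual C–H acid would quench a carbanion in step 6. The ketene may dimerise on concentration, and hot HCl may add to or isomerise the chain alkene.
Fallback (sets out from 7, returns at 9): 7 is silylated with hexamethyldisilazane to bis(trimethylsilyl) 2-[(E)-nonadec-14-en-1-yl]propanedioate F3. Oxalyl chloride with catalytic DMF in CH2Cl2 at 0 °C converts F3 into dichloride 8 under neutral, cold conditions, and 8 is now isolated. HCl is then removed at −30 °C with one equivalent of i-Pr2NEt in Et2O/hexane (amine dehydrochlorination of an acid chloride). The ammonium chloride is filtered off under argon and the cold filtrate of 9 goes directly into step 6.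

3. Step 7. C–S ionisation next to a carbonyl at two hindered quaternary carbons may be slow. Forcing conditions could then let divalent mercury add to the chain alkene or stay bound to the chelating product.
Fallback (sets out from 13, returns at 15): 13 is O-methylated with TMSCHN2 in MeOH/toluene to 6'-methoxy-2'-methyl-5'-[(E)-nonadec-14-en-1-yl]dispiro[[1,3]dithiane-2,1'-cyclohexane-3',2''-[1,3]dithian]-5'-en-4'-one F4. Both dithianes are then removed oxidatively with the trivalent iodine reagent PhI(OCOCF3)2 in aqueous MeCN, which tolerates isolated alkenes and no longer meets a free enol. This should give 2-hydroxy-5-methoxy-3-methyl-6-[(E)-nonadec-14-en-1-yl]cyclohexa-2,5-diene-1,4-dione F5. Hydrolysis of the vinylogous ester (2 M NaOH, EtOH, then HCl) gives 15.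

**Further compounds**

F1 | step 6 | (E)-N-methoxy-N-methylhenicos-16-enamide | CCCC/C=C/CCCCCCCCCCCCCCC(=O)N(C)OC
F2 | step 6 | methyl 2-{1-[2-((E)-henicos-16-enoyl)-1,3-dithian-2-yl]ethyl}-1,3-dithiane-2-carboxylate | CCCC/C=C/CCCCCCCCCCCCCCC(=O)C1(SCCCS1)C(C)C1(SCCCS1)C(=O)OC
F3 | step 4 | bis(trimethylsilyl) 2-[(E)-nonadec-14-en-1-yl]propanedioate | CCCC/C=C/CCCCCCCCCCCCCC(C(=O)O[Si](C)(C)C)C(=O)O[Si](C)(C)C
F4 | step 7 | 6'-methoxy-2'-methyl-5'-[(E)-nonadec-14-en-1-yl]dispiro[[1,3]dithiane-2,1'-cyclohexane-3',2''-[1,3]dithian]-5'-en-4'-one | CCCC/C=C/CCCCCCCCCCCCCC1=C(OC)C2(SCCCS2)C(C)C2(SCCCS2)C1=O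
F5 | step 7 | 2-hydroxy-5-methoxy-3-methyl-6-[(E)-nonadec-14-en-1-yl]cyclohexa-2,5-diene-1,4-dione | CCCC/C=C/CCCCCCCCCCCCCC1=C(OC)C(=O)C(C)=C(O)C1=O
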